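Remark on the chemistry: (−)-drimenol (1) is assumed to be a purchasable chiral-pool terpene (catalogue natural product); (R)-(−)-carvone (7) and all reagents are ordinary commercial chemicals.

## Analysis of the target

The target is a cis-fused 4a,5,6,8a-tetrahydro-2H-chromen-6-one: a dihydropyran ring O1–C2–C3=C4–C4a–C8a fused to a cyclohexenone ring C4a–C5–C6(=O)–C7(CH3)=C8–C8a. C4 carries an acetoxymethyl group, and C2 carries a trans-decalin (a drim-6-en-8α-ol, primed drimane numbering C1′–C10′), bonded through C9′, so that C2 is C11 of the drimane. There are seven stereocentres. C5′, C8′, C9′ and C10′ have the natural drimane configuration (5α-H, 8α-OH/8β-CH3, 9α-H, 10β-CH3). On the chromenone, H-2, H-4a and H-8a lie on one face (2R,4aR,8aR), so the pyran is 2,6-cis and the ring fusion is cis. The feature the route is built on is this: the ring C4a–C5–C6–C7(CH3)–C8–C8a together with C4, C3 and the acetoxymethyl carbon is an intact p-menthane skeleton with the ketone, the C7=C8 bond and the C4a configuration of (R)-carvone, oxygenated in addition at C8a. The drimane half is attached to this unit only through C2, by the bonds C2–C3 and C2–O1. Sensitive groups are the tertiary allylic alcohol at C8′ (ionisation, dehydration), the γ-alkoxy enone (epimerisation at C8a through the dienol, aromatisation if O1 leaves), the doubly allylic ether carbon C2 and the primary allylic acetate. The synthesis is hard for three reasons: O1 bridges two hindered secondary carbons (C2 sits next to C9′ between the quaternary C8′ and C10′); O1 must be cis to the C4a substituent although electrophiles attack a carvone dienol anti to it; and the C3=C4 bond must lie on the C2 side with the oxygen on the exocyclic carbon.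

## Retrosynthetic reasoning

17 to 16. Only the O–Si bond at C8′ is cut. The tertiary allylic alcohol is the most acid-labile group, so it is carried as its triethylsilyl ether from 5 onwards and freed last with buffered fluoride.

16 to 15 to 14. The C–O bond of the allylic acetate is cut and the C3=C4 bond is moved back to the exocyclic position. Forward, an ene-type allylic chlorination of the 4-methylene pyran 14 puts chlorine on the exocyclic carbon and shifts the double bond into the ring (15), and acetate displaces the chloride (16). This is chosen because an exocyclic methylene is exactly what the annulation below leaves behind. The ring-fusion hydrogen H-4a lies near the plane of that alkene, so the new double bond should go to C3.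

14 to 13 + 6 (key disconnection). Both bonds at C2 are cut: C2–O1 and C2–C3. C2 is the only atom that joins the two terpene halves, so this one cut separates the target into aldehyde 6 (the complete drimane half, C2 as the formyl carbon) and the hydroxy allylsilane 13, whose ten skeletal carbons are those of carvone 7. Forward, a Lewis-acid-promoted Prins-type annulation must form an oxocarbenium ion from a hindered aldehyde, close the pyran and set C2 from the existing centres C4a and C8a. No reagent control is needed, and the C9′ neighbourhood does not have to direct anything.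

13 to 12 to 11. No skeletal bond is cut; C8a is inverted. Oxygenation of the dienol ether 10 occurs anti to the C4a side chain and gives the trans alcohol 11, whereas the annulation needs the cis alcohol. A Mitsunobu esterification (12) and mild methanolysis (13) correct this.

11 to 10 to 9. The C8a–O bond is cut. Forward, the through-conjugated silyl dienol ether 10 of enone 9 is oxidised at its γ-carbon (vinylogous Rubottom oxidation). This uses the enone that carvone already has.

9 to 8 to 7. The C–Si bond, then the C–Cl bond, are cut. The isopropenyl methyl group of 7 is chlorinated by an ene-type reaction (8) and the allyl chloride is silylated under palladium catalysis (9). The π-allyl intermediate has equivalent termini, so there is no regiochemical question.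

6 to 5 to 4 to 2 to 1. The aldehyde comes from the primary alcohol. The tertiary allylic alcohol at C8′ with the C6′=C7′ bond comes from the C7′=C8′ alkene of 1 by α-face epoxidation (2), selenolate opening at C7′ (3) and selenoxide elimination (4). Silylation of both hydroxyls (5) and oxidative cleavage of the primary silyl ether give 6. All four decalin stereocentres come from the chiral pool.

## Alternatives that were turned down

Alternative 1: The textbook route cuts C2–C3 as a vinyl–carbinol bond and O1–C8a as an ether bond. Forward, a Nozaki–Hiyama–Kishi addition of the carvone-derived vinyl iodide A1 to aldehyde 6 would give the allylic alcohol A2, and the pyran would then be closed by γ-functionalisation of the enone and intramolecular displacement at C8a. It was turned down for three reasons. C2 would be set by addition to an aldehyde whose α-carbon lies between two quaternary centres, and no model predicts the face reliably. A1 needs a trisubstituted vinyl iodide of defined geometry, which the isopropenyl group of 7 does not offer without several extra steps. The closure at the γ-position of an enone competes with elimination and aromatisation.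

Alternative 2: The oxa-Michael route cuts O1–C2 with C4 as a ketone. Forward, the methyl ketone A3 (from ozonolysis of the side chain) would undergo aldol condensation with 6 to give enone A4, and intramolecular oxa-Michael addition under thermodynamic control would give the 2,6-cis tetrahydropyran-4-one A5. C4 would then be converted into the acetoxymethyl-bearing alkene by enol triflate formation and cross-coupling. It was turned down because A5 holds two ketones, the triflation must choose C3 over C4a, and the C1 unit is added at the end. It also still needs the cis C8a alcohol and is longer than the chosen route.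

Alternative 3: The boldest cut breaks C4a–C8a and O1–C2 together, an intramolecular hetero-Diels–Alder reaction. Forward, the furan A6 would be opened oxidatively to the (Z)-keto-enal A7, whose aldehyde would add across the diene C2=C3–C4=C4a, forming both rings of the chromenone and C2, C4a and C8a in one step. It was turned down because the facial selectivity would rest only on C9′ next to the diene terminus, for which no reliable model exists. A conjugated aldehyde is also a poor heterodienophile, and carbonyl-ene and polymerisation paths compete. The stereodefined triene A6 would cost more steps than both terpene fragments together, and the free C4a stereocentre of 7 would be given up.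

Key step: step 10

## Route

Step 1
Reactants: 1 (−)-drimenol (drim-7-en-11-ol)
Product: 2 7α,8α-epoxydriman-11-ol
Conditions: mCPBA, NaHCO3, CH2Cl2, 0 °C
Reagents that add atoms: mCPBA, OOC(=O)c1cccc(Cl)c1
Why: Prilezhaev epoxidation of the trisubstituted alkene; the β-face is shielded by the axial C10′ methyl group, so the oxygen should enter from the α-face.

Step 2
Reactants: 2 7α,8α-epoxydriman-11-ol
Product: 4 drim-6-ene-8α,11-diol, via 7β-(phenylselanyl)drimane-8α,11-diol 3 (not isolated)
Conditions: PhSeSePh, NaBH4, EtOH, reflux; then 30% H2O2, THF, 0 °C to rt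
Reagents that add atoms: none
Why: Epoxide-to-allylic-alcohol transposition by selenolate opening and selenoxide elimination; the selenolate attacks the secondary C7′ anti to the oxygen, which stays on C8′ with its α-configuration. The selenoxide can only eliminate towards C6′ because C8′ has no hydrogen.

Step 3
Reactants: 4 drim-6-ene-8α,11-diol
Product: 5 8α,11-bis(triethylsilyloxy)drim-6-ene
Conditions: TESOTf, 2,6-lutidine, CH2Cl2, −78 to 0 °C
Reagents that add atoms: triethylsilyl triflate, CC[Si](CC)(CC)OS(=O)(=O)C(F)(F)F
Why: A silyl triflate with a hindered pyridine base silylates the primary and also the hindered tertiary allylic hydroxyl without ionising it.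

Step 4
Reactants: 5 8α,11-bis(triethylsilyloxy)drim-6-ene
Product: 6 8α-(triethylsilyloxy)drim-6-en-11-al
Conditions: (COCl)2, DMSO, CH2Cl2, −78 to −30 °C; then Et3N
Reagents that add atoms: none
Why: Under Swern conditions a primary triethylsilyl ether is cleaved and oxidised directly to the aldehyde, while the tertiary silyl ether is too hindered to react. The equatorial formyl group at C9′ is the stable epimer, so C9′ is not at risk.

Step 5
Reactants: 7 (R)-(−)-carvone
Product: 8 (5R)-5-(3-chloroprop-1-en-2-yl)-2-methylcyclohex-2-en-1-one (10-chlorocarvone)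
Conditions: Ca(OCl)2, CO2 (dry ice), CH2Cl2/H2O, 0 °C
Reagents that add atoms: calcium hypochlorite, [Ca+2].[O-]Cl.[O-]Cl
Why: Ene-type allylic chlorination by hypochlorous acid attacks the electron-rich 1,1-disubstituted alkene and leaves the conjugated enone untouched; C4a is not involved.

Step 6
Reactants: 8 10-chlorocarvone
Product: 9 (5R)-2-methyl-5-[3-(trimethylsilyl)prop-1-en-2-yl]cyclohex-2-en-1-one
Conditions: Me3SiSiMe3, Pd(dba)2 (3 mol %), THF, 60 °C
Reagents that add atoms: hexamethyldisilane, C[Si](C)(C)[Si](C)(C)C
Why: Pd-catalysed silylation of an allylic chloride with a disilane through a π-allyl complex whose two termini are equivalent, so only one allylsilane can form. Hexamethyldisilane does not add to the enone.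

Step 7
Reactants: 9 the allylsilane enone
Product: 11 (4S,5R)-4-hydroxy-2-methyl-5-[3-(trimethylsilyl)prop-1-en-2-yl]cyclohex-2-en-1-one (trans), via 2-methyl-1-(trimethylsilyloxy)-5-[3-(trimethylsilyl)prop-1-en-2-yl]cyclohexa-1,3-diene 10 (not isolated)
Conditions: TMSOTf, Et3N, CH2Cl2, 0 °C to rt (equilibration); solvent exchange; DMDO, acetone, −78 °C; aq. citric acid
Reagents that add atoms: dimethyldioxirane, CC1(C)OO1
Why: Vinylogous Rubottom oxidation: equilibrating soft enolisation gives the through-conjugated dienol ether 10. The dioxirane epoxidises its terminal double bond anti to the C4a side chain, and the epoxide collapses to the γ-hydroxy enone, hence trans. At −78 °C the allylsilane alkene should not compete with the far more electron-rich dienol ether.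

Step 8
Reactants: 11 the trans γ-hydroxy enone
Product: 12 (4R,5R)-4-(4-nitrobenzoyloxy)-2-methyl-5-[3-(trimethylsilyl)prop-1-en-2-yl]cyclohex-2-en-1-one (cis)
Conditions: 4-O2NC6H4CO2H, PPh3, DIAD, toluene, 0 °C to rt
Reagents that add atoms: 4-nitrobenzoic acid, OC(=O)c1ccc(cc1)[N+](=O)[O-]
Why: Mitsunobu esterification; the carboxylate displaces the oxyphosphonium group at C8a by SN2 with inversion, which puts the oxygen cis to the C4a side chain.

Step 9
Reactants: 12 the cis 4-nitrobenzoate
Product: 13 (4R,5R)-4-hydroxy-2-methyl-5-[3-(trimethylsilyl)prop-1-en-2-yl]cyclohex-2-en-1-one (cis)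
Conditions: K2CO3 (0.2 equiv), MeOH, 0 °C
Reagents that add atoms: none
Why: Transesterification of the activated aryl ester under mild base; low temperature and short time are meant to prevent dienolisation and epimerisation at C8a, and the allylsilane is stable to methoxide.

Step 10
Reactants: 13 the cis hydroxy allylsilane; 6 8α-(triethylsilyloxy)drim-6-en-11-al
Product: 14 (2R,4aR,8aR)-7-methyl-4-methylidene-2-[8α-(triethylsilyloxy)-11-nordrim-6-en-9β-yl]-2,3,4,4a,5,8a-hexahydro-6H-chromen-6-one
Conditions: TMSOTf (1.1 equiv), Et2O, −78 °C; sat. aq. NaHCO3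
Reagents that add atoms: none
Why: TMSOTf converts alcohol 13 and aldehyde 6 into a mixed silyl acetal, which ionises to the (E)-oxocarbenium ion C8a–O1(+)=C2. The allylsilane terminus C3 attacks C2 and the β-silyl cation at C4 loses Me3Si to leave the exocyclic alkene; this is an intramolecular silyl-modified Sakurai (silyl-Prins) pyran annulation, the established way from hydroxy allylsilanes and aldehydes to cis-2,6-disubstituted 4-methylenetetrahydropyrans. The ring O1–C2–C3–C4–C4a–C8a closes in a 6-endo-trig mode through a chair. C2 is the only new stereocentre and is controlled by C8a and C4a: the drimane residue sits equatorial on the (E)-oxocarbenium ion, C8 is equatorial on C8a, and C5 is axial on C4a because an equatorial C5 would suffer A(1,3) strain with the in-plane CH2SiMe3/methylidene group on C4. H-2 therefore becomes axial and syn to H-8a, which is the (2R) configuration of the target. The step needs chemoselectivity for the aldehyde over the enone carbonyl and over ionisation of the tertiary allylic silyl ether at C8′; only the aldehyde can form an acetal with the hydroxyl, the reaction is run at −78 °C in ether, and the C8′ oxygen is shielded by the triethylsilyl group and its quaternary carbon. Cyclisation should outrun protodesilylation because the nucleophile is held four atoms from the cationic carbon.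

Step 11
Reactants: 14 the 4-methylidene pyran
Product: 15 (2R,4aR,8aR)-4-(chloromethyl)-7-methyl-2-[8α-(triethylsilyloxy)-11-nordrim-6-en-9β-yl]-4a,5-dihydro-2H-chromen-6(8aH)-one
Conditions: Ca(OCl)2, CO2 (dry ice), CH2Cl2/H2O, 0 °C
Reagents that add atoms: calcium hypochlorite, [Ca+2].[O-]Cl.[O-]Cl
Why: Ene-type allylic chlorination of the exocyclic 1,1-disubstituted alkene: chlorine adds to the exocyclic carbon and a proton is lost from the ring CH2 (C3), whose axial C–H is aligned. H-4a is equatorial on the pyran and lies near the alkene plane, so it should not be lost. The conjugated enone and the hindered cis-disubstituted C6′=C7′ alkene next to the silyloxy-bearing quaternary carbon are much less nucleophilic.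

Step 12
Reactants: 15 the allylic chloride
Product: 16 [(2R,4aR,8aR)-7-methyl-6-oxo-2-[8α-(triethylsilyloxy)-11-nordrim-6-en-9β-yl]-4a,5,6,8a-tetrahydro-2H-chromen-4-yl]methyl acetate
Conditions: KOAc, 18-crown-6 (cat.), DMF, 40 °C
Reagents that add atoms: potassium acetate, CC(=O)[O-].[K+]
Why: SN2 displacement of a primary allylic chloride by acetate; direct attack at the unhindered CH2 is favoured over SN2′ at C3, and the weakly basic conditions leave the γ-alkoxy enone alone.

Step 13
Reactants: 16 the silyl-protected acetate
Product: 17 the target, [(2R,4aR,8aR)-2-(8α-hydroxy-11-nordrim-6-en-9β-yl)-7-methyl-6-oxo-4a,5,6,8a-tetrahydro-2H-chromen-4-yl]methyl acetate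
Conditions: HF·pyridine, pyridine, THF, 0 °C to rt
Reagents that add atoms: none
Why: Fluoride cleavage of the triethylsilyl ether under pyridine-buffered conditions, which should neither ionise the tertiary allylic alcohol nor touch the acetate or the enone.

## Compound list

1 | (−)-drimenol (drim-7-en-11-ol) | OC[C@@H]1[C@@]2(C)CCCC(C)(C)[C@@H]2CC=C1C | starting material
2 | 7α,8α-epoxydriman-11-ol | OC[C@@H]1[C@@]2(C)CCCC(C)(C)[C@@H]2C[C@H]3O[C@@]13C | intermediate
3 | 7β-(phenylselanyl)drimane-8α,11-diol | OC[C@@H]1[C@@]2(C)CCCC(C)(C)[C@@H]2C[C@H]([Se]c3ccccc3)[C@@]1(C)O | intermediate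
4 | drim-6-ene-8α,11-diol | OC[C@@H]1[C@@]2(C)CCCC(C)(C)[C@@H]2C=C[C@@]1(C)O | intermediate
5 | 8α,11-bis(triethylsilyloxy)drim-6-ene | CC[Si](CC)(CC)OC[C@@H]1[C@@]2(C)CCCC(C)(C)[C@@H]2C=C[C@@]1(C)O[Si](CC)(CC)CC | intermediate
6 | 8α-(triethylsilyloxy)drim-6-en-11-al | O=C[C@@H]1[C@@]2(C)CCCC(C)(C)[C@@H]2C=C[C@@]1(C)O[Si](CC)(CC)CC | intermediate
7 | (R)-(−)-carvone | C=C(C)[C@H]1CC(=O)C(C)=CC1 | starting material
8 | (5R)-5-(3-chloroprop-1-en-2-yl)-2-methylcyclohex-2-en-1-one (10-chlorocarvone) | C=C(CCl)[C@H]1CC(=O)C(C)=CC1 | intermediate
9 | (5R)-2-methyl-5-[3-(trimethylsilyl)prop-1-en-2-yl]cyclohex-2-en-1-one | C=C(C[Si](C)(C)C)[C@H]1CC(=O)C(C)=CC1 | intermediate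
10 | 2-methyl-1-(trimethylsilyloxy)-5-[3-(trimethylsilyl)prop-1-en-2-yl]cyclohexa-1,3-diene (side-chain carbon configured as in 9) | C=C(C[Si](C)(C)C)[C@H]1CC(O[Si](C)(C)C)=C(C)C=C1 | intermediate
11 | (4S,5R)-4-hydroxy-2-methyl-5-[3-(trimethylsilyl)prop-1-en-2-yl]cyclohex-2-en-1-one (trans) | C=C(C[Si](C)(C)C)[C@H]1CC(=O)C(C)=C[C@@H]1O | intermediate
12 | (4R,5R)-4-(4-nitrobenzoyloxy)-2-methyl-5-[3-(trimethylsilyl)prop-1-en-2-yl]cyclohex-2-en-1-one (cis) | C=C(C[Si](C)(C)C)[C@H]1CC(=O)C(C)=C[C@H]1OC(=O)c2ccc(cc2)[N+](=O)[O-] | intermediate
13 | (4R,5R)-4-hydroxy-2-methyl-5-[3-(trimethylsilyl)prop-1-en-2-yl]cyclohex-2-en-1-one (cis) | C=C(C[Si](C)(C)C)[C@H]1CC(=O)C(C)=C[C@H]1O | intermediate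
14 | (2R,4aR,8aR)-7-methyl-4-methylidene-2-[8α-(triethylsilyloxy)-11-nordrim-6-en-9β-yl]-2,3,4,4a,5,8a-hexahydro-6H-chromen-6-one | C=C1C[C@H]([C@@H]2[C@@]3(C)CCCC(C)(C)[C@@H]3C=C[C@@]2(C)O[Si](CC)(CC)CC)O[C@@H]2C=C(C)C(=O)C[C@H]12 | intermediate
15 | (2R,4aR,8aR)-4-(chloromethyl)-7-methyl-2-[8α-(triethylsilyloxy)-11-nordrim-6-en-9β-yl]-4a,5-dihydro-2H-chromen-6(8aH)-one | ClCC1=C[C@H]([C@@H]2[C@@]3(C)CCCC(C)(C)[C@@H]3C=C[C@@]2(C)O[Si](CC)(CC)CC)O[C@@H]2C=C(C)C(=O)C[C@H]12 | intermediate
16 | [(2R,4aR,8aR)-7-methyl-6-oxo-2-[8α-(triethylsilyloxy)-11-nordrim-6-en-9β-yl]-4a,5,6,8a-tetrahydro-2H-chromen-4-yl]methyl acetate | CC(=O)OCC1=C[C@H]([C@@H]2[C@@]3(C)CCCC(C)(C)[C@@H]3C=C[C@@]2(C)O[Si](CC)(CC)CC)O[C@@H]2C=C(C)C(=O)C[C@H]12 | intermediate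
17 | [(2R,4aR,8aR)-2-(8α-hydroxy-11-nordrim-6-en-9β-yl)-7-methyl-6-oxo-4a,5,6,8a-tetrahydro-2H-chromen-4-yl]methyl acetate (CNP0180075.1) | CC(=O)OCC1=C[C@H]([C@@H]2[C@@]3(C)CCCC(C)(C)[C@@H]3C=C[C@@]2(C)O)O[C@@H]2C=C(C)C(=O)C[C@H]12 | target

## Step count and risk

Total step count: 13. Longest linear sequence: 9 steps (7 to 17, steps 5 to 13); the drimane branch (steps 1 to 4) joins at step 10.

Least certain steps:

Step 10 (key step). The most likely failure is Lewis-acid ionisation of the tertiary allylic silyl ether at C8′, followed by elimination to a diene, before the very hindered aldehyde has formed the oxocarbenium ion. A second risk is poor discrimination between the two chair transition states (C5 axial against C8 axial), which would erode the selectivity at C2. The fallback sets out from 11 and 6 and comes back at 14; it forms the C2–C3 bond first and uses the natural trans oxygen at C8a as a leaving group. Mesylation of 11 gives the trans mesylate F1. A BF3·OEt2-mediated Hosomi–Sakurai addition of F1 to 6 at −78 °C gives the homoallylic alcohol F2. Its alkoxide (NaH, THF, 0 °C) closes the pyran by SN2 at C8a with inversion to give 14. In this fallback C2 depends on the facial bias of the aldehyde, so a C2 epimer would have to be separated.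

Step 2. Opening of the rigid 7α,8α-epoxide at C7′ has to proceed against the diaxial preference (attack at the tertiary C8′ is blocked), so the selenolate addition may be slow and incomplete. The fallback sets out from 1 and comes back at 5. Silylation of 1 gives drimenyl triethylsilyl ether F3. Allylic oxidation (CrO3·3,5-dimethylpyrazole) gives the 7-en-6-one F4. Nucleophilic epoxidation (H2O2, NaOH) from the α-face gives the 7α,8α-epoxy-6-ketone F5. A Wharton transposition (N2H4·H2O, AcOH) gives the 8α-hydroxy-6-ene F6, and silylation of the tertiary hydroxyl gives 5.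

Step 7. Enolisation may stop at the cross-conjugated dienol ether, which would lead to hydroxylation at C5; the dioxirane may also attack the allylsilane. The fallback sets out from 9 and comes back at 11. The potassium dienolate (KOtBu, THF/tBuOH, −20 °C), which is through-conjugated under equilibration, is oxygenated with O2 at the γ-carbon anti to the side chain to give the γ-hydroperoxide F7, and triethyl phosphite present in the flask reduces it to 11.

Step 8. Activation of the γ-hydroxyl next to the branched C4a may lead to elimination towards a dienone and aromatisation, or to incomplete inversion. The fallback sets out from 11 and comes back at 13. The trans mesylate F1 is displaced with caesium acetate and 18-crown-6 in toluene to give the cis acetate F8, and methanolysis (K2CO3, MeOH, 0 °C) gives 13.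

Step 11. Proton loss may occur partly from C4a, giving the tetrasubstituted alkene, and hypochlorous acid may add to the C6′=C7′ alkene. The fallback sets out from 14 and comes back at 16. A Schenck ene reaction with singlet oxygen (O2, tetraphenylporphyrin, hν, CH2Cl2) abstracts the axial hydrogen at C3 and gives the allylic hydroperoxide F9. Triphenylphosphine reduces it to the allylic alcohol F10, and acetylation (Ac2O, pyridine, DMAP) gives 16.

## Further compounds

F1 | step 10 | (4S,5R)-4-(methanesulfonyloxy)-2-methyl-5-[3-(trimethylsilyl)prop-1-en-2-yl]cyclohex-2-en-1-one (trans mesylate) | C=C(C[Si](C)(C)C)[C@H]1CC(=O)C(C)=C[C@@H]1OS(C)(=O)=O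
F2 | step 10 | Sakurai adduct: trans-4-(methanesulfonyloxy)-5-{4-hydroxy-4-[8α-(triethylsilyloxy)-11-nordrim-6-en-9β-yl]but-1-en-2-yl}-2-methylcyclohex-2-en-1-one (carbinol carbon configured as C2 of 14) | C=C(C[C@@H](O)[C@@H]2[C@@]3(C)CCCC(C)(C)[C@@H]3C=C[C@@]2(C)O[Si](CC)(CC)CC)[C@H]1CC(=O)C(C)=C[C@@H]1OS(C)(=O)=O
F3 | step 2 | 11-(triethylsilyloxy)drim-7-ene | CC[Si](CC)(CC)OC[C@@H]1[C@@]2(C)CCCC(C)(C)[C@@H]2CC=C1C
F4 | step 2 | 11-(triethylsilyloxy)drim-7-en-6-one | CC[Si](CC)(CC)OC[C@@H]1[C@@]2(C)CCCC(C)(C)[C@@H]2C(=O)C=C1C
F5 | step 2 | 7α,8α-epoxy-11-(triethylsilyloxy)driman-6-one | CC[Si](CC)(CC)OC[C@@H]1[C@@]2(C)CCCC(C)(C)[C@@H]2C(=O)[C@H]3O[C@@]13C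
F6 | step 2 | 11-(triethylsilyloxy)drim-6-en-8α-ol | CC[Si](CC)(CC)OC[C@@H]1[C@@]2(C)CCCC(C)(C)[C@@H]2C=C[C@@]1(C)O
F7 | step 7 | (4S,5R)-4-hydroperoxy-2-methyl-5-[3-(trimethylsilyl)prop-1-en-2-yl]cyclohex-2-en-1-one (trans) | C=C(C[Si](C)(C)C)[C@H]1CC(=O)C(C)=C[C@@H]1OO
F8 | step 8 | (4R,5R)-4-acetoxy-2-methyl-5-[3-(trimethylsilyl)prop-1-en-2-yl]cyclohex-2-en-1-one (cis) | C=C(C[Si](C)(C)C)[C@H]1CC(=O)C(C)=C[C@H]1OC(C)=O
F9 | step 11 | (2R,4aR,8aR)-4-(hydroperoxymethyl)-7-methyl-2-[8α-(triethylsilyloxy)-11-nordrim-6-en-9β-yl]-4a,5-dihydro-2H-chromen-6(8aH)-one | OOCC1=C[C@H]([C@@H]2[C@@]3(C)CCCC(C)(C)[C@@H]3C=C[C@@]2(C)O[Si](CC)(CC)CC)O[C@@H]2C=C(C)C(=O)C[C@H]12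
F10 | step 11 | (2R,4aR,8aR)-4-(hydroxymethyl)-7-methyl-2-[8α-(triethylsilyloxy)-11-nordrim-6-en-9β-yl]-4a,5-dihydro-2H-chromen-6(8aH)-one | OCC1=C[C@H]([C@@H]2[C@@]3(C)CCCC(C)(C)[C@@H]3C=C[C@@]2(C)O[Si](CC)(CC)CC)O[C@@H]2C=C(C)C(=O)C[C@H]12
A1 | alternative 1 | (R)-5-[(E)-3-acetoxy-1-iodoprop-1-en-2-yl]-2-methylcyclohex-2-en-1-one (iodine cis to the ring carbon) | CC(=O)OC/C(=C/I)[C@H]1CC(=O)C(C)=CC1
A2 | alternative 1 | Nozaki–Hiyama–Kishi adduct: allylic alcohol joining the drimane carbinol carbon to the carvone-derived vinyl group | CC(=O)OC/C(=C/[C@@H](O)[C@@H]2[C@@]3(C)CCCC(C)(C)[C@@H]3C=C[C@@]2(C)O[Si](CC)(CC)CC)[C@H]1CC(=O)C(C)=CC1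
A3 | alternative 2 | cis-5-acetyl-4-hydroxy-2-methylcyclohex-2-en-1-one (C5 as in (R)-carvone) | CC(=O)[C@H]1CC(=O)C(C)=C[C@H]1O
A4 | alternative 2 | aldol condensation product: (E)-enone between A3 and aldehyde 6 | O=C(/C=C/[C@@H]2[C@@]3(C)CCCC(C)(C)[C@@H]3C=C[C@@]2(C)O[Si](CC)(CC)CC)[C@H]1CC(=O)C(C)=C[C@H]1O
A5 | alternative 2 | 2,6-cis tetrahydropyran-4-one: (2R,4aS,8aR)-7-methyl-2-[8α-(triethylsilyloxy)-11-nordrim-6-en-9β-yl]-2,3,4a,5-tetrahydro-4H-chromene-4,6(8aH)-dione | O=C1C[C@H]([C@@H]2[C@@]3(C)CCCC(C)(C)[C@@H]3C=C[C@@]2(C)O[Si](CC)(CC)CC)O[C@@H]2C=C(C)C(=O)C[C@H]12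
A6 | alternative 3 | 2-dienyl-3-methylfuran: (2Z,4E)-2-[2-(3-methylfuran-2-yl)ethylidene]-4-[8α-(triethylsilyloxy)-11-nordrim-6-en-9β-yl]but-3-en-1-yl acetate | Cc1ccoc1C/C=C(COC(C)=O)/C=C/[C@@H]1[C@@]2(C)CCCC(C)(C)[C@@H]2C=C[C@@]1(C)O[Si](CC)(CC)CC
A7 | alternative 3 | (Z)-keto-enal from oxidative opening of A6 | O=C/C=C(C)\C(=O)C/C=C(COC(C)=O)/C=C/[C@@H]1[C@@]2(C)CCCC(C)(C)[C@@H]2C=C[C@@]1(C)O[Si](CC)(CC)CC
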